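**Retrosynthetic overview**
1. Target 10 ⇒ Mizoroki–Heck disconnection of the aryl–CH=CH bond: aryl iodide 8 + 2-methylbut-3-en-2-ol.
2. 8 ⇒ light-driven Ni-catalysed aryl–prenyl coupling that desymmetrises the diiodide 6 with prenyl acetate (key C–C bond, photochemical).
3. 6 ⇒ glycoside hydrolysis, O-methylation and phenoxide-directed diiodination of (2S)-naringin.
4. No ring is formed: rings A, C and B and the C2 (S) centre are bought intact in naringin. Its 7-O-sugar acts as the built-in protecting group for O-7.

Assumption: commercial naringin is used as the single (2S) epimer. The 2R epimer is a diastereomer while the sugar is attached, so it can be detected and removed by recrystallisation at compounds 1, 3 or 5. Enantiopurity is checked by chiral HPLC at 6 and 10.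

**Step 1**
Reactants: 1 (2S)-naringin; 2 iodine
Product: 3 (2S)-3',5'-diiodonaringin
Conditions: I2 (2.1 equiv), KI, NaHCO3 (pH ≈ 8), MeOH–H2O, 0 °C; then Na2S2O3, AcOH to pH 5
Reagents that add atoms: iodine, II
Why: Electrophilic aromatic iodination under phenoxide control goes only to the two positions ortho to the 4'-phenoxide (para blocked), because the A ring has no free phenoxide (O-7 glycosylated, 5-OH hydrogen-bonded to C4=O) and I2/I3⁻ is too weak to attack the neutral ring; cold, weakly basic conditions leave C2 untouched.

**Step 2**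
Reactants: 3; 4 (trimethylsilyl)diazomethane
Product: 5 (2S)-3',5'-diiodo-4'-O-methylnaringin
Conditions: TMSCHN2 (1.5 equiv), MeOH–THF, 0 °C → rt
Reagents that add atoms: (trimethylsilyl)diazomethane, C[Si](C)(C)C=[N+]=[N-] (supplies the O-methyl carbon)
Why: Diazoalkane O-methylation of the acidic 2,6-diiodophenol (pKa ≈ 6.5) proceeds without base, so the chelated 5-OH and the sugar hydroxyls do not react, O-7 stays blocked by the sugar, and C2 cannot epimerise.

**Step 3**
Reactants: 5
Product: 6 (2S)-5,7-dihydroxy-2-(3,5-diiodo-4-methoxyphenyl)chroman-4-one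
Conditions: 2 M HCl, MeOH–H2O (1:1), 80 °C, 3 h; cool, filter
Reagents that add atoms: none
Why: Acid-catalysed glycoside hydrolysis releases the 7-OH before any acid-sensitive side chain is present; aryl iodides and the aryl methyl ether are stable, and a 4'-methoxyflavanone does not ring-open at C2 under acid.

**Step 4**
Reactants: 6; 7 prenyl acetate (3-methylbut-2-en-1-yl acetate)
Product: 8 (2S)-5,7-dihydroxy-2-[3-iodo-4-methoxy-5-(3-methylbut-2-en-1-yl)phenyl]chroman-4-one
Conditions: 7 (1.1 equiv), NiBr2·dme (10 mol%), dtbbpy (12 mol%), 4CzIPN (2 mol%), Hantzsch ester (1.3 equiv), 2,6-lutidine (1.5 equiv), DMA, 450 nm LEDs, 20 °C, stop at ~90% conversion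
Reagents that add atoms: prenyl acetate, CC(C)=CCOC(C)=O (prenyl group only)
Why: Proposed new method: a light-driven, metal-reductant-free Ni-catalysed reductive aryl–allyl cross-electrophile coupling used as a desymmetrising mono-prenylation of a 2,6-diiodoanisole on an unprotected 5,7-dihydroxyflavanone. Excited 4CzIPN is reductively quenched by Hantzsch ester and the reduced dye turns Ni(II) over to low-valent Ni; this adds into one C–I bond (activated by the second, meta iodine), the reduced aryl–Ni(I) ionises prenyl acetate to an aryl–Ni(III)(η3-prenyl), and reductive elimination at the unsubstituted allyl terminus gives the linear prenyl arene. The product's remaining C–I sits on a more electron-rich, more hindered ring and reacts more slowly, which favours mono-coupling; 450 nm light is not absorbed by the flavanone, so C2 is not at risk. Closest known reaction types: Ni/Zn (or Mn) reductive coupling of aryl halides with allylic acetates, and Ni/photoredox aryl–alkyl cross-electrophile coupling.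

**Step 5**
Reactants: 8; 9 2-methylbut-3-en-2-ol
Product: 10 (target) (2S)-5,7-dihydroxy-2-{3-[(E)-3-hydroxy-3-methylbut-1-en-1-yl]-4-methoxy-5-(3-methylbut-2-en-1-yl)phenyl}chroman-4-one
Conditions: 9 (3 equiv), Pd(OAc)2 (5 mol%), n-Bu4NCl (1 equiv), NaHCO3 (2.5 equiv), DMF, 60 °C
Reagents that add atoms: 2-methylbut-3-en-2-ol, CC(C)(O)C=C
Why: Mizoroki–Heck reaction (Jeffery conditions) of the aryl iodide with a terminal alkene whose carbinol carbon is quaternary, so β-hydride elimination can only give the (E)-styrenyl tertiary alcohol; the trisubstituted prenyl alkene is not a Heck acceptor and the weak base does not epimerise the 4'-methoxyflavanone.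

**Compound list**
1 | (2S)-naringin | C[C@H]1[C@@H]([C@H]([C@H]([C@@H](O1)O[C@@H]2[C@H]([C@@H]([C@H](O[C@H]2Oc3cc(O)c4C(=O)C[C@H](Oc4c3)c5ccc(O)cc5)CO)O)O)O)O)O | starting material
2 | iodine | II | starting material
3 | (2S)-3',5'-diiodonaringin | C[C@H]1[C@@H]([C@H]([C@H]([C@@H](O1)O[C@@H]2[C@H]([C@@H]([C@H](O[C@H]2Oc3cc(O)c4C(=O)C[C@H](Oc4c3)c5cc(I)c(O)c(I)c5)CO)O)O)O)O)O | intermediate
4 | (trimethylsilyl)diazomethane | C[Si](C)(C)C=[N+]=[N-] | starting material
5 | (2S)-3',5'-diiodo-4'-O-methylnaringin | C[C@H]1[C@@H]([C@H]([C@H]([C@@H](O1)O[C@@H]2[C@H]([C@@H]([C@H](O[C@H]2Oc3cc(O)c4C(=O)C[C@H](Oc4c3)c5cc(I)c(OC)c(I)c5)CO)O)O)O)O)O | intermediate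
6 | (2S)-5,7-dihydroxy-2-(3,5-diiodo-4-methoxyphenyl)chroman-4-one | O=C1C[C@H](Oc2cc(O)cc(O)c12)c1cc(I)c(OC)c(I)c1 | intermediate
7 | prenyl acetate | CC(C)=CCOC(C)=O | starting material
8 | (2S)-5,7-dihydroxy-2-[3-iodo-4-methoxy-5-(3-methylbut-2-en-1-yl)phenyl]chroman-4-one | O=C1C[C@H](Oc2cc(O)cc(O)c12)c1cc(I)c(OC)c(CC=C(C)C)c1 | intermediate
9 | 2-methylbut-3-en-2-ol | CC(C)(O)C=C | starting material
10 | (2S)-5,7-dihydroxy-2-{3-[(E)-3-hydroxy-3-methylbut-1-en-1-yl]-4-methoxy-5-(3-methylbut-2-en-1-yl)phenyl}chroman-4-one | O=C1C[C@H](Oc2cc(O)cc(O)c12)c1cc(CC=C(C)C)c(OC)c(/C=C/C(C)(C)O)c1 | target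

**Totals**
Total steps: 5. Longest linear sequence: 5.

**Three steps most likely to fail**
- **Step 4 (proposed new step).** Risks are Ni sequestration by the 5-OH/C4=O chelate or free phenols, hydrodeiodination, over-prenylation, and branched (reverse-prenyl) product. Fallback (known chemistry): Stille coupling of 6 with tributyl(3-methylbut-2-en-1-yl)stannane (Pd(PPh3)4, DMF, 80 °C, neutral) using limiting stannane, accepting a statistical mono-coupling and recycling recovered 6.
- **Step 1.** Risks are competing iodination at C6/C8 of the A ring and partial C2 epimerisation through the 4'-phenoxide. Fallback: drop electrophilic halogenation and install both C5 units from O-4' by two rounds of Pd-catalysed O-(1,1-dimethylallyl)ation and thermal aromatic Claisen rearrangement on naringin. Then O-methylate, deglycosylate, and convert one prenyl group into the (E)-3-hydroxy-3-methylbutenyl group by hydroxyselenation (PhSeCl, H2O) and selenoxide elimination at partial conversion.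
- **Step 5.** Risks are Pd–H isomerisation of the prenyl group into conjugation and base-induced erosion at C2 at 60 °C. Fallback: Suzuki–Miyaura coupling of 8 with commercial (E)-2-methyl-4-(4,4,5,5-tetramethyl-1,3,2-dioxaborolan-2-yl)but-3-en-2-ol (Pd(dppf)Cl2, aq. K3PO4, THF, 40 °C), which generates no Pd–H and fixes the E geometry in the reagent.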